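The pyrrole is traced back, across its N1–C5 bond, to a pyridazine with one more nitrogen. The key step exploits that the N1–C2(CO2Me)–C3(tricosyl)–C4(H) edge of the pyrrole ring already exists as N2–C3–C4–C5 of dimethyl 4-tricosylpyridazine-3,6-dicarboxylate, a diazine made electron-poor by its two nitrogens and two esters. Zinc in acetic acid should reduce this ring, break N–N, join one nitrogen to the carbon that held the other and expel ammonia: ring contraction to the pyrrole in one operation. The precursor comes from a terminal alkyne and a tetrazine diester; the extra C5 ester is finally removed by selective saponification and decarboxylation.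

Key step: step 4

Remark: the target has no stereocentre. Carbons 2–24 of the C24 aldehyde form the tricosyl chain and its carbonyl carbon becomes pyrrole C3, while the diazo carbon of the homologation reagent becomes C4–H. All C24–C25 intermediates are waxes, hence the warm or THF-containing media.

Step 1
Reactants: 1 tetracosan-1-ol
Product: 2 tetracosanal
Conditions: IBX (1.5 equiv), EtOAc, 80 °C; filter, concentrate
Reagents that add atoms: none
Why: Hypervalent-iodine oxidation of a primary alcohol with IBX stops at the aldehyde without over-oxidation, and hot ethyl acetate dissolves the waxy alcohol while the reagent and its reduced form stay insoluble and are filtered off.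

Step 2
Reactants: 2 tetracosanal; 3 dimethyl (1-diazo-2-oxopropyl)phosphonate (Ohira–Bestmann reagent)
Product: 5 pentacos-1-yne, via 1-diazopentacos-1-ene 4 (not isolated)
Conditions: 3 (1.3 equiv), K2CO3 (2 equiv), MeOH/THF 1:1, 25 °C
Reagents that add atoms: none
Why: Ohira–Bestmann variant of the Seyferth–Gilbert homologation, in which methanolysis of 3 frees the dimethyl (diazomethyl)phosphonate anion, Horner–Wadsworth–Emmons-type olefination of the aldehyde gives diazoalkene 4, and loss of N2 followed by a 1,2-hydride shift in the alkylidene carbene gives the terminal alkyne under base mild enough for an enolisable aldehyde.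

Step 3
Reactants: 5 pentacos-1-yne; 6 dimethyl 1,2,4,5-tetrazine-3,6-dicarboxylate
Product: 8 dimethyl 4-tricosylpyridazine-3,6-dicarboxylate, via tetraazabicyclooctatriene adduct 7 (not isolated)
Conditions: 6 (1.3 equiv, two portions), dry 1,4-dioxane, 100 °C, Ar
Reagents that add atoms: none
Why: Inverse-electron-demand Diels–Alder reaction (Carboni–Lindsey type) of the electron-poor tetrazine across C3 and C6 with the alkyne gives bicycle 7, which loses N2 by a retro-Diels–Alder step and is then already aromatic; the symmetric diene leaves no regiochemical question, and heating compensates for the modest reactivity of an unactivated terminal alkyne.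

Step 4
Reactants: 8 dimethyl 4-tricosylpyridazine-3,6-dicarboxylate
Product: 12 dimethyl 3-tricosyl-1H-pyrrole-2,5-dicarboxylate, via 1,4-dihydropyridazine 9 (not isolated), via open-chain amino imine 10 (not isolated), via cyclic aminal 11 (not isolated)
Conditions: Zn dust (10 equiv), AcOH/THF 4:1, 25 → 45 °C
Reagents that add atoms: none
Why: Zinc transfers two electrons to the diazine ring, whose acceptor level is lowered by the two ring nitrogens and by the esters on C3 and C6, and protonation by acetic acid gives the ester-stabilised 1,4-dihydropyridazine 9 (a cyclic ene-hydrazine/hydrazone). A second two-electron reduction breaks the weak N–N bond and opens the ring to the (Z)-amino imine 10, in which the enamine nitrogen and the arm carrying the imine carbon sit on the same side of the C=C bond. The amino nitrogen adds to that imine carbon in a 5-exo-trig closure, which forms the one new N–C bond and the five-membered ring (aminal 11), and loss of ammonia across the aminal carbon and the adjacent CH2 aromatises 11 to pyrrole 12. The closest known reaction type is the zinc–acetic acid reductive ring contraction of 1,2-diazine-3,6-dicarboxylates to pyrrole-2,5-dicarboxylates, applied here to a 4-alkyl substrate. No lasting stereocentre is created, since the aminal carbon of 11 is transient and racemic. The step needs only chemoselectivity (reduction of the diazine and its N–N bond while esters, chain and product pyrrole stay untouched), which the much easier reduction of the electron-poor diazine should secure; which nitrogen is kept is immaterial, because closure from either end gives the same pyrrole.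

Step 5
Reactants: 12 dimethyl 3-tricosyl-1H-pyrrole-2,5-dicarboxylate
Product: 14 5-(methoxycarbonyl)-4-tricosyl-1H-pyrrole-2-carboxylic acid, via lithium carboxylate 13 (not isolated)
Conditions: LiOH·H2O (1.5 equiv), THF/MeOH/H2O 4:1:1, 25 °C; then 1 M HCl
Reagents that add atoms: lithium hydroxide, [Li+].[OH-]
Why: Ester saponification (BAc2) should occur faster at the C5 ester, flanked only by C4–H, than at the C2 ester, which is shielded by the first methylene groups of the C3 chain and made less electrophilic by that alkyl donor, and the carboxylate of 13 deactivates the remaining ester through the electron-rich ring so that hydrolysis should stop at the mono-acid.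

Step 6
Reactants: 14 5-(methoxycarbonyl)-4-tricosyl-1H-pyrrole-2-carboxylic acid
Product: 15 methyl 3-tricosyl-1H-pyrrole-2-carboxylate (target)
Conditions: Cu powder (0.2 equiv), quinoline, 200 °C, Ar
Reagents that add atoms: none
Why: Copper-assisted thermal protodecarboxylation of a pyrrole-2-carboxylic acid, by ipso-protonation or cupration at the α-carbon and loss of CO2, is a classical way to free a pyrrole α-position, and neither the methyl ester nor the saturated chain reacts under these neutral, anhydrous conditions.

Compound list
1 | tetracosan-1-ol | CCCCCCCCCCCCCCCCCCCCCCCCO | starting material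
2 | tetracosanal | CCCCCCCCCCCCCCCCCCCCCCCC=O | intermediate
3 | dimethyl (1-diazo-2-oxopropyl)phosphonate (Ohira–Bestmann reagent) | COP(=O)(OC)C(=[N+]=[N-])C(C)=O | starting material
4 | 1-diazopentacos-1-ene (not isolated) | CCCCCCCCCCCCCCCCCCCCCCCC=C=[N+]=[N-] | intermediate
5 | pentacos-1-yne | CCCCCCCCCCCCCCCCCCCCCCCC#C | intermediate
6 | dimethyl 1,2,4,5-tetrazine-3,6-dicarboxylate | COC(=O)c1nnc(C(=O)OC)nn1 | starting material
7 | dimethyl 7-tricosyl-2,3,5,6-tetraazabicyclo[2.2.2]octa-2,5,7-triene-1,4-dicarboxylate (not isolated) | COC(=O)C12N=NC(C(=O)OC)(N=N1)C=C2CCCCCCCCCCCCCCCCCCCCCCC | intermediate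
8 | dimethyl 4-tricosylpyridazine-3,6-dicarboxylate | CCCCCCCCCCCCCCCCCCCCCCCc1cc(C(=O)OC)nnc1C(=O)OC | intermediate
9 | dimethyl 5-tricosyl-1,4-dihydropyridazine-3,6-dicarboxylate (not isolated) | CCCCCCCCCCCCCCCCCCCCCCCC1=C(C(=O)OC)NN=C(C(=O)OC)C1 | intermediate
10 | dimethyl (2Z)-2-amino-5-imino-3-tricosylhex-2-enedioate (not isolated) | CCCCCCCCCCCCCCCCCCCCCCC/C(CC(=N)C(=O)OC)=C(/N)C(=O)OC | intermediate
11 | dimethyl 2-amino-4-tricosyl-2,3-dihydro-1H-pyrrole-2,5-dicarboxylate (racemic, not isolated) | CCCCCCCCCCCCCCCCCCCCCCCC1=C(C(=O)OC)NC(N)(C(=O)OC)C1 | intermediate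
12 | dimethyl 3-tricosyl-1H-pyrrole-2,5-dicarboxylate | CCCCCCCCCCCCCCCCCCCCCCCc1cc(C(=O)OC)[nH]c1C(=O)OC | intermediate
13 | lithium 5-(methoxycarbonyl)-4-tricosyl-1H-pyrrole-2-carboxylate (not isolated) | CCCCCCCCCCCCCCCCCCCCCCCc1cc(C(=O)[O-])[nH]c1C(=O)OC.[Li+] | intermediate
14 | 5-(methoxycarbonyl)-4-tricosyl-1H-pyrrole-2-carboxylic acid | CCCCCCCCCCCCCCCCCCCCCCCc1cc(C(=O)O)[nH]c1C(=O)OC | intermediate
15 | methyl 3-tricosyl-1H-pyrrole-2-carboxylate | CCCCCCCCCCCCCCCCCCCCCCCc1cc[nH]c1C(=O)OC | target

Total step count: 6
Longest linear sequence: 6 steps (from 1 to 15; compounds 3 and 6 enter as purchased materials)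

Steps most likely to fail

Step 4 (key step, where the route is meant to carry its risk). The reduction may stall at the dihydro stage because the waxy diester dissolves poorly in acetic acid, or the opened amino imine may hydrolyse instead of closing. The fallback builds the ring differently, setting out from 2 and returning at 15. Henry addition of nitromethane to tetracosanal (KOtBu cat., THF/t-BuOH) should give 1-nitropentacosan-2-ol F1, and acetylation (Ac2O, DMAP cat.) should give 1-nitropentacosan-2-yl acetate F2. In a Barton–Zard pyrrole synthesis with methyl isocyanoacetate and DBU (2.2 equiv, THF), F2 should eliminate acetic acid in the flask to (E)-1-nitropentacos-1-ene F3. Conjugate addition of the isocyanoacetate carbanion to the chain-bearing carbon, 5-endo-dig closure of the nitronate onto the isocyanide carbon and loss of nitrous acid would place the tricosyl group at C3 next to the C2 ester and give 15 directly.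

Step 5. The discrimination between the two methyl esters may be insufficient, with attack also at the C2 ester or progression to the diacid. The fallback sets out from 12 and returns at 14; it moves the discrimination to an acyl-transfer esterification of the free diacid and gives the two carboxyl groups orthogonal esters. Exhaustive saponification (NaOH excess, aq. EtOH/THF, reflux; HCl) should give 3-tricosyl-1H-pyrrole-2,5-dicarboxylic acid F4. Carbodiimide esterification of the unhindered C5 acid with one equivalent of benzyl alcohol (EDC·HCl, DMAP cat., CH2Cl2/THF, 0 °C) should give 5-[(benzyloxy)carbonyl]-3-tricosyl-1H-pyrrole-2-carboxylic acid F5. Methylation of the remaining acid with trimethylsilyldiazomethane (toluene/MeOH) should give 5-benzyl 2-methyl 3-tricosyl-1H-pyrrole-2,5-dicarboxylate F6, which can be freed of any regioisomer by chromatography at the neutral diester stage. Hydrogenolysis (H2, Pd/C, THF) would then free the C5 acid 14.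

Step 3. Cycloaddition of the unactivated alkyne may be too slow to compete with thermal or hydrolytic decomposition of the tetrazine. The fallback replaces the alkyne by an electron-rich enol ether, setting out from 2 and returning at 8. Wittig methoxymethylenation of tetracosanal ((methoxymethyl)triphenylphosphonium chloride, KOtBu, THF, 0 °C) should give 1-methoxypentacos-1-ene F7 as an E/Z mixture, both isomers being usable. This enol ether should add to tetrazine 6 in dioxane at 25 °C, and loss of N2 gives dimethyl 4-methoxy-5-tricosyl-4,5-dihydropyridazine-3,6-dicarboxylate F8. Elimination of methanol, spontaneous or on warming with a trace of acid, would aromatise it to 8.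

Further compounds
F1 | step 4 | 1-nitropentacosan-2-ol (racemic) | CCCCCCCCCCCCCCCCCCCCCCCC(O)C[N+](=O)[O-]
F2 | step 4 | 1-nitropentacosan-2-yl acetate (racemic) | CCCCCCCCCCCCCCCCCCCCCCCC(OC(C)=O)C[N+](=O)[O-]
F3 | step 4 | (E)-1-nitropentacos-1-ene | CCCCCCCCCCCCCCCCCCCCCCC/C=C/[N+](=O)[O-]
F4 | step 5 | 3-tricosyl-1H-pyrrole-2,5-dicarboxylic acid | CCCCCCCCCCCCCCCCCCCCCCCc1cc(C(=O)O)[nH]c1C(=O)O
F5 | step 5 | 5-[(benzyloxy)carbonyl]-3-tricosyl-1H-pyrrole-2-carboxylic acid | CCCCCCCCCCCCCCCCCCCCCCCc1cc(C(=O)OCc2ccccc2)[nH]c1C(=O)O
F6 | step 5 | 5-benzyl 2-methyl 3-tricosyl-1H-pyrrole-2,5-dicarboxylate | CCCCCCCCCCCCCCCCCCCCCCCc1cc(C(=O)OCc2ccccc2)[nH]c1C(=O)OC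
F7 | step 3 | 1-methoxypentacos-1-ene (E/Z mixture) | CCCCCCCCCCCCCCCCCCCCCCCC=COC
F8 | step 3 | dimethyl 4-methoxy-5-tricosyl-4,5-dihydropyridazine-3,6-dicarboxylate (diastereomer mixture) | CCCCCCCCCCCCCCCCCCCCCCCC1C(OC)C(C(=O)OC)=NN=C1C(=O)OC
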